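The numbers are made up; the flask was simulated.

I was asked how much of the charged solid substrate stands as target and crystals together at the end of the run, and which change lifts that most.

    gas phase ⇌ dissolved gas, rate k1*(csat - [dissolved gas]) (k1 = 0.14 min⁻¹, csat = 4.2 mM)
    dissolved gas + target → over-reaction product (k2 = 2.7 M⁻¹ min⁻¹)
    starting material + dissolved gas → target (k3 = 1.2 M⁻¹ min⁻¹)
    crystals ⇌ target, rate k4*(cs4 - [target]) while solid is left; crystals form when [target] > cs4 (cs4 = 0.52 mM, k4 = 2.3 min⁻¹)
    solid substrate ⇌ starting material, rate k5*(cs5 - [starting material]) while solid is left; crystals form when [starting material] > cs5 (cs5 = 12 mM, k5 = 0.0077 min⁻¹)
    starting material → side product (k6 = 0.0069 min⁻¹)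

solid substrate 0.050 M; gas phase 4.2 mM (held); time 12 h

- zeta: doubling the solubility in step 4, all else as stated
- theta: doubling the saturation concentration of gas phase, all else as stated
- eta: doubling the dissolution coefficient of step 4, all else as stated
- beta: doubling the solubility in step 5, all else as stated

1. the target and crystals together standing at 12 h, as a percentage of the solid substrate charged
2. the change that raises the amount of target and crystals together at 12 h, in percent of the solid substrate charged most ("none" if none brings more than 2 percentage points) (zeta / theta / eta / beta / none)
3. amount of target and crystals together at 12 h, in percent of the solid substrate charged, after eta

- what is said of target includes crystals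
- crystals, solid substrate is a solid; its amount is given per volume of the solution
- at the start none of the gas is dissolved
- at the start none of the solid substrate is in solution
- run time (flask): 12 h

**Branch share.** The gas phase is held, and transfer outruns what dissolved starting material can use, so I took dissolved gas at saturation. Starting material then had two parallel drains: towards target, pseudo-first-order at 0.00504 min⁻¹, and towards side product at 0.0069 min⁻¹. I called the part leaving towards target the branch share: the first drain over the sum of both, 42.2 %.

**Turned round.** For the branch towards target to take the larger part, the first drain would have to exceed the second. This flask stood at 0.730 of that, and theta at 1.46, with a share of 59.4 %.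

**My reckoning.** Balancing feed against both drains, I put starting material at 9.41 % of the charge and the amount passed through the branch at 80.9 %, which the charge covers. With dissolved target taken at its solubility, I put over-reaction at 8.49 %, so I expected 25.7 %, and the same after eta, whose coefficient enters none of this reckoning. For theta I reckoned 37.4 %. For beta, a doubled throughput exceeds the charge, so I capped it at the whole charge, which gave 33.7 %. I chose theta.

**The forecast.** The forecast gave 22.9 %, 23 % after eta, and theta as best; of eta it said that the change “therefore does almost nothing”. My figure for this flask stood higher than the forecast's, though we chose the same change.

**The result.** The simulation gave 22.8 %, 22.9 % after eta, and theta as best, worth 11 percentage points against 9.4 points for beta. In this flask at 12.0 h the products read a branch share of 41.0 %, close to my 42.2 %, while 74.5 % had passed, less than my 80.9 %. The neighbour flask, read at 3.0 h, held target 4.37 %, over-reaction product 1.58 % and side product 8.54 %, a branch share of 41.1 %.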